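## Retrosynthetic overview
1. Benzofuran: cut O1–C2 and C3–C3a, which opens the furan ring to 2,4-dihydroxy-5-iodoacetophenone and a terminal (S,E)-enyne (Sonogashira coupling, then 5-endo-dig closure).
2. Enyne: one-carbon homologation of the (S,E)-2-methylpent-2-enal (Colvin rearrangement).
3. Enal: E-selective Wittig reaction of Ph3P=C(CH3)CHO with the (R)-2-arylpropanal. The aldehyde and the only stereocentre come from asymmetric hydroformylation of the 6-vinylchromene.
4. Vinylchromene: Wittig methylenation of the 6-carbaldehyde, which comes from Vilsmeier–Haack formylation of commercial 7-methoxy-2,2-dimethyl-2H-chromene.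
5. Ring order: the chromene bicycle and the acetophenone benzene ring are bought intact. The furan ring is the only ring made, in the last step.

Assumption: (R,R)-Ph-BPE is taken to give the (R)-aldehyde from 4 as it does from styrene (the (S,S)-ligand is used if the first run shows the opposite sense). The expected 90–94 % ee is raised to a single enantiomer by recrystallising 11.

## Route

Step 1
Reactants: 1 7-methoxy-2,2-dimethyl-2H-chromene (CAS 17598-02-6)
Product: 3 7-methoxy-2,2-dimethyl-2H-chromene-6-carbaldehyde, via iminium salt 2 (not isolated)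
Conditions: POCl3 (1.2 equiv), DMF, 0 °C to 40 °C; then 2 M aq NaOH, 0 °C
Reagents that add atoms: N,N-dimethylformamide CN(C)C=O; water O
Why: In this Vilsmeier–Haack formylation the chloroiminium ion attacks C6, which is para to the ring oxygen and ortho to OMe and is the least hindered activated position, while the C3=C4 bond next to the quaternary C2 does not react.

Step 2
Reactants: 3 7-methoxy-2,2-dimethyl-2H-chromene-6-carbaldehyde
Product: 4 6-ethenyl-7-methoxy-2,2-dimethyl-2H-chromene
Conditions: MePPh3Br (1.3 equiv), KOtBu (1.25 equiv), THF, 0 °C to rt; product stored with BHT and used promptly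
Reagents that add atoms: methyltriphenylphosphonium bromide C[P+](c1ccccc1)(c1ccccc1)c1ccccc1.[Br-]
Why: Wittig methylenation of a non-enolisable aryl aldehyde is reliable, and nothing else in 3 reacts with the ylide.

Step 3
Reactants: 4 6-ethenyl-7-methoxy-2,2-dimethyl-2H-chromene
Product: 6 (2E,4S)-4-(7-methoxy-2,2-dimethyl-2H-chromen-6-yl)-2-methylpent-2-enal, via (R)-2-arylpropanal 5 (not isolated)
Conditions: Rh(acac)(CO)2 (0.5 mol %), (R,R)-Ph-BPE [1,2-bis((2R,5R)-2,5-diphenylphospholan-1-yl)ethane, 0.6 mol %], CO/H2 (1:1, 10 bar), toluene, 60 °C; vent; Ph3P=C(CH3)CHO (1.4 equiv), 70 °C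
Reagents that add atoms: carbon monoxide [C-]#[O+]; 2-(triphenylphosphoranylidene)propanal CC(C=O)=P(c1ccccc1)(c1ccccc1)c1ccccc1
Why: In the asymmetric hydroformylation the rhodium hydride adds to the terminal vinyl group in the branched (benzyl-stabilised) sense inside the C2-symmetric bisphospholane pocket and so sets the (R)-aldehyde, the weakly basic stabilised ylide then traps it in the same pot by E-selective Wittig olefination before it can enolise (R becomes S only because CHO outranks aryl and the alkenyl carbon does not), and the hindered chromene alkene is left alone.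

Step 4
Reactants: 6 (2E,4S)-4-(7-methoxy-2,2-dimethyl-2H-chromen-6-yl)-2-methylpent-2-enal
Product: 7 7-methoxy-2,2-dimethyl-6-[(2S,3E)-4-methylhex-3-en-5-yn-2-yl]-2H-chromene
Conditions: TMSCHN2 (1.2 equiv), n-BuLi (1.2 equiv), THF, −78 °C; add 6; −78 °C to rt; H2O
Reagents that add atoms: trimethylsilyldiazomethane C[Si](C)(C)C=[N+]=[N-]
Why: In the Colvin rearrangement fast 1,2-addition at −78 °C, loss of LiOSiMe3 and N2, and a 1,2-hydrogen shift turn CHO into C≡CH without touching the alkene geometry or the γ-stereocentre.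

Step 5
Reactants: 8 1-(2,4-dihydroxyphenyl)ethanone (2,4-dihydroxyacetophenone)
Product: 9 1-(2,4-dihydroxy-5-iodophenyl)ethanone
Conditions: ICl (1.05 equiv), AcOH, rt; recrystallise
Reagents that add atoms: iodine monochloride ClI
Why: Electrophilic aromatic iodination under acidic, non-phenoxide conditions goes to C5, which is ortho to the 4-OH and para to the 2-OH, rather than to the crowded C3 between the two hydroxyls.

Step 6
Reactants: 7 7-methoxy-2,2-dimethyl-6-[(2S,3E)-4-methylhex-3-en-5-yn-2-yl]-2H-chromene; 9 1-(2,4-dihydroxy-5-iodophenyl)ethanone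
Product: 11 1-{6-hydroxy-2-[(2E,4S)-4-(7-methoxy-2,2-dimethyl-2H-chromen-6-yl)pent-2-en-2-yl]-1-benzofuran-5-yl}ethanone (target CNP0347774.1), via 2-alkynylphenol 10 (not isolated)
Conditions: PdCl2(PPh3)2 (3 mol %), CuI (5 mol %), Et3N (4 equiv), degassed DMF, rt then 60 °C
Reagents that add atoms: none
Why: Zerovalent palladium inserts into the C–I bond for the Sonogashira coupling, the free 4-OH ortho to the new alkyne then adds 5-endo-dig (heteroannulation) to close the furan ring, and the chelated 2-OH, the ketone, both alkenes and the stereocentre are inert to Et3N at 60 °C.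

## Compound list
1 | 7-methoxy-2,2-dimethyl-2H-chromene | COc1cc2c(cc1)C=CC(C)(C)O2 | starting material
2 | N-[(7-methoxy-2,2-dimethyl-2H-chromen-6-yl)methylidene]-N-methylmethanaminium dichlorophosphate | COc1cc2c(cc1C=[N+](C)C)C=CC(C)(C)O2.[O-]P(=O)(Cl)Cl | intermediate
3 | 7-methoxy-2,2-dimethyl-2H-chromene-6-carbaldehyde | COc1cc2c(cc1C=O)C=CC(C)(C)O2 | intermediate
4 | 6-ethenyl-7-methoxy-2,2-dimethyl-2H-chromene | COc1cc2c(cc1C=C)C=CC(C)(C)O2 | intermediate
5 | (2R)-2-(7-methoxy-2,2-dimethyl-2H-chromen-6-yl)propanal (same spatial arrangement as in 11) | COc1cc2c(cc1[C@@H](C)C=O)C=CC(C)(C)O2 | intermediate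
6 | (2E,4S)-4-(7-methoxy-2,2-dimethyl-2H-chromen-6-yl)-2-methylpent-2-enal | COc1cc2c(cc1[C@@H](C)/C=C(\C)C=O)C=CC(C)(C)O2 | intermediate
7 | 7-methoxy-2,2-dimethyl-6-[(2S,3E)-4-methylhex-3-en-5-yn-2-yl]-2H-chromene | COc1cc2c(cc1[C@@H](C)/C=C(\C)C#C)C=CC(C)(C)O2 | intermediate
8 | 1-(2,4-dihydroxyphenyl)ethanone | CC(=O)c1ccc(O)cc1O | starting material
9 | 1-(2,4-dihydroxy-5-iodophenyl)ethanone | CC(=O)c1cc(I)c(O)cc1O | intermediate
10 | 1-{2,4-dihydroxy-5-[(3E,5S)-5-(7-methoxy-2,2-dimethyl-2H-chromen-6-yl)-3-methylhex-3-en-1-yn-1-yl]phenyl}ethanone | COc1cc2c(cc1[C@@H](C)/C=C(\C)C#Cc1cc(C(C)=O)c(O)cc1O)C=CC(C)(C)O2 | intermediate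
11 | 1-{6-hydroxy-2-[(2E,4S)-4-(7-methoxy-2,2-dimethyl-2H-chromen-6-yl)pent-2-en-2-yl]-1-benzofuran-5-yl}ethanone | COc1cc2c(cc1[C@@H](C)/C=C(\C)c1cc3cc(C(C)=O)c(O)cc3o1)C=CC(C)(C)O2 | target

## Step count and risks
Total step count: 6 (each one-pot sequence counted once).
Longest linear sequence: 5 (steps 1, 2, 3, 4, 6).

**Step 3.** The risks are branched selectivity and ee with an ortho-substituted, electron-rich styrene, and partial racemisation of 5 during the slow Wittig reaction.
- The fallback sets out from 4 and comes back to the route at 6, and it never passes through an α-aryl aldehyde.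
- Nickel-catalysed asymmetric hydrovinylation of 4 gives 6-[(2S)-but-3-en-2-yl]-7-methoxy-2,2-dimethyl-2H-chromene F1, whose stereocentre cannot enolise. Conditions: [(C3H5)NiBr]2, NaB[3,5-(CF3)2C6H3]4, the BINOL/bis(1-phenylethyl)amine phosphoramidite of the sense that gives the S product, ethene 1 atm, CH2Cl2, −70 °C.
- Cross-metathesis of this alkene with excess methacrolein gives the E-enal 6. Conditions: second-generation Hoveyda–Grubbs catalyst, 1,4-benzoquinone, CH2Cl2, 40 °C.

**Step 4.** The risks are γ-deprotonation of the enal by the lithiated diazo reagent and a low-yielding rearrangement.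
- The fallback sets out from 6 and comes back at 7 by a Corey–Fuchs sequence.
- CBr4/PPh3 (CH2Cl2, 0 °C) turns the aldehyde into 6-[(2S,3E)-6,6-dibromo-4-methylhexa-3,5-dien-2-yl]-7-methoxy-2,2-dimethyl-2H-chromene F2.
- n-BuLi (2.1 equiv, THF, −78 °C) converts it by Br/Li exchange and Fritsch–Buttenberg–Wiechell rearrangement into the lithium acetylide of 7 F3, and water then gives 7.

**Step 6.** The risks are Glaser dimerisation of 7, sluggish coupling of the free resorcinol-type iodide, and incomplete ring closure.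
- The fallback sets out from 9 and comes back at 10. It separates coupling from ring closure.
- Ac2O (1.05 equiv), pyridine, CH2Cl2, 0 °C acetylates only the non-chelated 4-OH to give 4-acetyl-5-hydroxy-2-iodophenyl acetate F4.
- Sonogashira coupling with 7 at rt (PdCl2(PPh3)2, CuI, Et3N, THF) stops at the isolable 4-acetyl-5-hydroxy-2-[(3E,5S)-5-(7-methoxy-2,2-dimethyl-2H-chromen-6-yl)-3-methylhex-3-en-1-yn-1-yl]phenyl acetate F5.
- K2CO3 in MeOH at 50 °C removes the acetate to give 10, which closes to 11 under the same base.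

## Further compounds
F1 | step 3 | 6-[(2S)-but-3-en-2-yl]-7-methoxy-2,2-dimethyl-2H-chromene | COc1cc2c(cc1[C@@H](C)C=C)C=CC(C)(C)O2
F2 | step 4 | 6-[(2S,3E)-6,6-dibromo-4-methylhexa-3,5-dien-2-yl]-7-methoxy-2,2-dimethyl-2H-chromene | COc1cc2c(cc1[C@@H](C)/C=C(\C)C=C(Br)Br)C=CC(C)(C)O2
F3 | step 4 | lithium acetylide of 7 | COc1cc2c(cc1[C@@H](C)/C=C(\C)C#C[Li])C=CC(C)(C)O2
F4 | step 6 | 4-acetyl-5-hydroxy-2-iodophenyl acetate | CC(=O)Oc1cc(O)c(C(C)=O)cc1I
F5 | step 6 | 4-acetyl-5-hydroxy-2-[(3E,5S)-5-(7-methoxy-2,2-dimethyl-2H-chromen-6-yl)-3-methylhex-3-en-1-yn-1-yl]phenyl acetate | COc1cc2c(cc1[C@@H](C)/C=C(\C)C#Cc1cc(C(C)=O)c(O)cc1OC(C)=O)C=CC(C)(C)O2
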